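## Analysis of the target

The target (28) is a bicyclo[3.3.1]nonan-9-one. Ring A (C1, C2, C3, C4, C5, C9) and ring B (C1, C8, C7, C6, C5, C9) share the bridgeheads C1 and C5 and the ketone C9, and an (E)-7-oxododec-2-enoyl amide sits on the nitrogen at C3. Seven stereocentres (1S,3S,4R,5S,6S,7S,8S) lie on nine carbons; only C2 is unfunctionalised. The C3 nitrogen (equatorial) and the C4 hydroxyl (axial) are cis on the face of ring A turned away from the C6–C8 bridge. The C6 hydroxyl is axial on ring B and points toward the C9 carbonyl, the C7–C8 epoxide lies on the same face of ring B, and C1 carries a tertiary hydroxyl. Sensitive groups are the epoxide (acid, nucleophiles), the β-hydroxy ketone C6–OH/C9=O (retro-aldol opening of ring B), the tertiary α-ketol C1–OH/C9=O (α-ketol rearrangement), and the enamide and chain ketone (conjugate addition, enamine formation). The difficulty is the density of heteroatom stereocentres on a bridged core, a fully substituted bridgehead carbinol, and placing N at C3 and O at C4 on a six-membered ring whose two halves are almost alike. The strategy rests on one feature: both α carbons of the C9 ketone, C1 and C5, are bonded to the ends of the unit C8–C7–C6. The C6 carbinol is β to C9 (an aldol oxygen), and with the epoxide read as an oxidised C7=C8 alkene, C8 is the β carbon of an enal whose carbonyl carbon is C6. Ring B is therefore the Michael–aldol adduct of a propynal unit across the ketone of a ring A α-ketol, whose carbonyl must sit at C9 and not at C1.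

## Retrosynthetic reasoning

**28 to 27.** The two C–O bonds of the epoxide are cut first. The epoxide is the group least tolerant of the acid needed to free the amine, so it is made last. The forward reaction has to deliver oxygen to C7=C8 on the face of the axial C6 hydroxyl only, and leave the electron-poor enamide alkene untouched; a hydroxyl-directed metal-catalysed epoxidation meets both needs.

**27 to 18 and 25.** The amide N–C(O) bond is cut next. The chain contains a ketone and a Michael acceptor that would compete in an amine-catalysed step, so acid 25 is attached only after the core is complete. Acid 25 comes from lactone 19: reduction to lactol 20, olefination with ylide 21 to hydroxy ester 23, oxidation to keto ester 24 and ester cleavage. The lactone carbinol carbon becomes the chain ketone, so its configuration is irrelevant.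

**18 to 16 to 15.** The carbonyl that ties N3 to O4 is removed. Direct hydrolysis of an oxazolidinone needs hot base, which the β-hydroxy ketone and α-ketol would not survive. The ring is instead activated on nitrogen (16) and opened by mild methanolysis, the same acylation masking the C6 hydroxyl against retro-aldol.

**15 to 11 and 12 (key disconnection).** C1–C8 and C5–C6 are cut together. This removes ring B, two skeletal bonds and three stereocentres (C1, C5, C6) in one operation, and leaves a monocyclic α-ketol 11 and propynal (12). No other pair of cuts uses the C9 carbonyl twice. The forward reaction must make C1 the first nucleophile, add on the face opposite the cis-fused oxazolidinone, reach the Z enal, and close ring B by aldol at C5.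

**11 to 10 to 9.** The C9 ketone is carried as a dimethyl ketal. Setting the ketone by late oxidation of one of two neighbouring carbinols was rejected, because C1 and C9 would differ only in a remote N versus O substituent. The oxazolidinone of 10 arises from the bridged carbamate 9 by transfer of the carbonyl from O1 to O4, which frees the C1 hydroxyl that the key step needs.

**9 to 8 to 7 to 5.** C3–N and C4–O are cut together. A carbamate tether on the C1 oxygen of 5 delivers nitrogen to C3 through a six-membered ring and oxygen to C4 suprafacially. This fixes three things at once: N on C3 rather than C4, the cis N/O relation, and the absolute configuration at C3 and C4 by relay from C1. C1 is a relay centre: it is erased by enolisation in the key step and set again there.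

**5 to 4 to 3 to 1.** The C1 carbinol is set by enantioselective reduction of ketone 4. Racemic alcohol 3 comes from enol ether 1, whose substitution pattern already encodes which carbon is the carbonyl (C9), which carries the hydroxyl (C1) and which alkene (C3=C4) remains.

## Alternatives that were turned down

**Alternative 1:** The disconnection is C5–C6 of ring B alone, with ring A built afterwards. In the forward step a catalytic mercuric salt, Hg(OCOCF3)2, in aqueous acetone hydrates the exocyclic enol ether of the hexopyranoside A1. The hemiacetal opens to a keto aldehyde and the mercury enolate carbon (target C5) adds to the aldehyde (target C6) to give ring B ketone A2.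
- For: the oxygenated carbons C1, C8, C7 and C6 come from the carbohydrate pool with secure absolute configuration, and the carbocyclisation is a dependable reaction on a familiar substrate class. On precedent it is stronger than the chosen key step, and it does not depend on a late directed epoxidation.
- Against: A2 is one ring and one skeletal bond. C2, C3 and C4 with their nitrogen and oxygen still have to be bridged across C1 and C5, and C1 is a secondary benzyloxy carbon that must become a fully substituted bridgehead by C–C bond formation. Three orthogonal protecting groups are needed, and the β-hydroxy ketone dehydrates easily once C5 is enolised for a second closure.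
- Comparison: about seven steps to A1 and at least as many after A2, against eight to 11. The chosen route offers the whole bicycle, two bonds and three stereocentres in one step, with one protecting group.

**Alternative 2:** The disconnection is the C3–N bond on the finished, epoxidised core. In the forward step the primary carbamate A3 on the C4 oxygen is oxidised with PhI(OAc)2 in the presence of Rh2(OAc)4 and MgO. The rhodium nitrene inserts into the exo C3–H bond to give the cis-fused oxazolidinone A4.
- For: the cis N/O relation is automatic, because insertion is suprafacial from the C4 oxygen, and nitrogen need not be carried through the synthesis. On stereochemical certainty it equals the tethered delivery used in step 6 of the chosen route.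
- Against: it makes no skeletal bond and no ring; the entire oxygenated bicycle must exist first. C3–H is an unactivated secondary methylene, whereas such insertions favour tertiary, allylic or α-oxygen C–H bonds. The oxazolidinone must then be opened in the presence of the epoxide.
- Comparison: this is a functionalisation, not a construction. The chosen route puts nitrogen in at the cyclohexene stage, where nothing sensitive is present, and spends its risk on building the skeleton.

**Alternative 3:** The disconnection is C1–C9. In the forward step a triazolium-derived carbene adds to the C9 aldehyde on C5 of the (Z)-cyclooct-2-enone A5. The acyl-anion equivalent adds across the ring to the C1 ketone and gives A6 with both six-membered rings.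
- For: A6 is the protected counterpart of 15. There is no question of which α carbon reacts, the C6 centre and the alkene geometry are set beforehand, and aldehyde–ketone benzoin cyclisations are catalytic and mild. On regiochemical certainty, and on independence from a reversible aldol, it is stronger than the chosen step.
- Against: A5 is an eight-membered enone with four contiguous stereocentres and three protecting groups, reachable only by a long sequence ending in a medium-ring closure. Its aldehyde α carbon C5 lies between two β-silyloxy carbons, so epimerisation and β-elimination threaten at the enaminol stage. The acceptor is a deactivated conjugated ketone.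
- Comparison: the same bicycle is made, but from a medium ring that costs far more than 11. The chosen route offers a six-membered precursor and a three-carbon reagent.

Key step: step 9

Assumption: core compounds use the bicyclo[3.3.1]nonane locants C1–C9 of the analysis; lactone 19 is used as the racemate because its carbinol centre becomes the chain ketone; propynal 12 is handled as a cold toluene solution.

## Route

Step 1
Reactants: 1 1-methoxycyclohexa-1,4-diene
Product: 3 (±)-6,6-dimethoxycyclohex-3-en-1-ol, via methoxy epoxide 2 (not isolated)
Conditions: mCPBA (1.0 equiv), MeOH, −20 °C → 0 °C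
Reagents that add atoms: mCPBA, O=C(OO)c1cccc(Cl)c1; methanol, CO
Why: Prilezhaev epoxidation is chemoselective for the electron-rich enol ether over the isolated alkene, and methanol opens epoxide 2 at the acetal carbon through the oxocarbenium ion to give the α-hydroxy dimethyl ketal; the product is racemic.

Step 2
Reactants: 3 (±)-6,6-dimethoxycyclohex-3-en-1-ol
Product: 4 6,6-dimethoxycyclohex-3-en-1-one
Conditions: Dess–Martin periodinane, NaHCO3, CH2Cl2, 0 °C → rt
Reagents that add atoms: none
Why: Dess–Martin oxidation under buffered, non-basic conditions should leave the β,γ-alkene out of conjugation; the ketone is used directly.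

Step 3
Reactants: 4 6,6-dimethoxycyclohex-3-en-1-one
Product: 5 (R)-6,6-dimethoxycyclohex-3-en-1-ol
Conditions: (S)-1-methyl-3,3-diphenyltetrahydro-1H,3H-pyrrolo[1,2-c][1,3,2]oxazaborole (10 mol%), catecholborane, toluene, −78 °C
Reagents that add atoms: none
Why: Corey–Bakshi–Shibata reduction with the quaternary ketal carbon as the large substituent should deliver hydride to the face that gives the (R)-carbinol (sense to be confirmed by Mosher analysis); catecholborane at low temperature spares the alkene, and the enantiomeric purity can be raised later by crystallising 9 or 10.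

Step 4
Reactants: 5 (R)-6,6-dimethoxycyclohex-3-en-1-ol
Product: 7 (R)-6,6-dimethoxycyclohex-3-en-1-yl N-hydroxycarbamate, via acyl imidazole 6 (not isolated)
Conditions: carbonyldiimidazole, MeCN, 40 °C; then NH2OH·HCl, imidazole, rt
Reagents that add atoms: carbonyldiimidazole, O=C(n1ccnc1)n1ccnc1; hydroxylamine hydrochloride, NO.Cl
Why: Carbamoylation through the acyl imidazole: hydroxylamine attacks with its more nucleophilic nitrogen, giving the N-hydroxycarbamate without touching the ketal or the stereocentre.

Step 5
Reactants: 7 (R)-6,6-dimethoxycyclohex-3-en-1-yl N-hydroxycarbamate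
Product: 8 (R)-6,6-dimethoxycyclohex-3-en-1-yl N-(pentafluorobenzoyloxy)carbamate
Conditions: C6F5COCl, Et3N, Et2O, −10 °C
Reagents that add atoms: pentafluorobenzoyl chloride, O=C(Cl)c1c(F)c(F)c(F)c(F)c1F
Why: O-acylation of the hydroxamic N–OH, the most acidic site, installs the N–O bond that later serves as internal oxidant and nitrogen source.

Step 6
Reactants: 8 (R)-6,6-dimethoxycyclohex-3-en-1-yl N-(pentafluorobenzoyloxy)carbamate
Product: 9 (1R,5S,6R)-6-hydroxy-8,8-dimethoxy-2-oxa-4-azabicyclo[3.3.1]nonan-3-one (core locants: carbamate from O1 to N3, hydroxyl on C4)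
Conditions: K2OsO2(OH)4 (4 mol%), t-BuOH/H2O (3:1), rt
Reagents that add atoms: water, O
Why: Tethered aminohydroxylation: the N–O bond oxidises hexavalent osmium to a tethered octavalent imido species that adds suprafacially across C3=C4 from the face of the C1 oxygen. The six-membered tether puts N on C3 (N on C4 would need a seven-membered bridge), and hydrolysis of the osmate ester leaves the C4 hydroxyl cis to N, so C3 (S) and C4 (R) are set by C1.

Step 7
Reactants: 9 (1R,5S,6R)-6-hydroxy-8,8-dimethoxy-2-oxa-4-azabicyclo[3.3.1]nonan-3-one
Product: 10 (3aS,5R,7aR)-5-hydroxy-6,6-dimethoxyhexahydro-1,3-benzoxazol-2(3H)-one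
Conditions: DBU (20 mol%), MeCN, 50 °C
Reagents that add atoms: none
Why: Base-catalysed intramolecular transcarbamoylation (O-to-O acyl shift): the C4 alkoxide adds to the carbamate carbonyl and the C1 oxygen leaves, so the bridged 1,3-diaxial six-membered carbamate should relax to the cis-fused five-membered oxazolidinone; no stereocentre is touched and the C1 hydroxyl is released.

Step 8
Reactants: 10 (3aS,5R,7aR)-5-hydroxy-6,6-dimethoxyhexahydro-1,3-benzoxazol-2(3H)-one
Product: 11 (3aS,5R,7aR)-5-hydroxyhexahydro-1,3-benzoxazole-2,6-dione (ring A ketone)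
Conditions: HCl (1 M aq.)/THF (1:4), rt
Reagents that add atoms: water, O
Why: Acid-catalysed ketal hydrolysis; the oxazolidinone is acid-stable, and without an enolate the β-carbamoyloxy ketone cannot eliminate, so the ketone appears only at C9.

Step 9
Reactants: 11 (3aS,5R,7aR)-5-hydroxyhexahydro-1,3-benzoxazole-2,6-dione; 12 propynal
Product: 15 (1S,3S,4R,5R,6R)-3-amino-1,4,6-trihydroxybicyclo[3.3.1]non-7-en-9-one N3,O4-cyclic carbamate, via E-enal Michael adduct 13 (not isolated), via Z-enal Michael adduct 14 (not isolated)
Conditions: 12 (1.3 equiv, added slowly), pyrrolidine (20 mol%), PhCO2H (20 mol%), MeCN/H2O (20:1), 0 °C → rt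
Reagents that add atoms: none
Why: Proposed new method: pyrrolidine condenses with the C9 ketone of 11 to the enaminol C1=C9 (the hydroxylated side is preferred, as for hydroxyacetone in enamine catalysis); its C1 adds to the alkyne terminus of 12, and protonation gives enals 13 and 14, which interconvert by reversible conjugate addition of the amine, only 14 being able to reach C5. The closest known reaction type is the amine-mediated Michael–aldol α,α′-annulation of cyclohexanones with acrolein to bicyclo[3.3.1]nonan-9-ones; the ynal partner and the α-ketol donor are the extension. Ring B closes by a 6-(enolendo)-exo-trig aldol of the C5 enamine onto the aldehyde carbon C6; no other ring is formed. C1 is set by axial attack on the half-chair enaminol with C3–N pseudoequatorial, that is on the face opposite the cis-fused oxazolidinone, because the other face would put the new bond 1,3-diaxial to C3–N. C5 is set by the tether, which allows bonding only on the face that already carries C8. C6 is set by a hydrogen-bonded transition state that holds the aldehyde oxygen toward the enamine nitrogen; the aldol being reversible, the product should settle on the axial hydroxyl hydrogen-bonded to the C9 carbonyl. The step needs C- over O-alkylation of the ketol, C1 before C5 as nucleophile, and survival of the C4 carbamate oxygen β to the ketone; the acid-buffered amine medium, the enaminol preference and slow addition of 12 at 0 °C address these. Once C1 is quaternary, C5 is the only enolisable position and the bicycle can neither dehydrate nor eliminate toward a bridgehead (Bredt).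

Step 10
Reactants: 15 (1S,3S,4R,5R,6R)-3-amino-1,4,6-trihydroxybicyclo[3.3.1]non-7-en-9-one N3,O4-cyclic carbamate
Product: 16 N3-(tert-butoxycarbonyl)-O6-(tert-butoxycarbonyl) derivative of 15 (1S,3S,4R,5R,6R)
Conditions: Boc2O (2.5 equiv), DMAP (0.2 equiv), Et3N, THF, 0 °C → rt
Reagents that add atoms: di-tert-butyl dicarbonate, CC(C)(C)OC(=O)OC(=O)OC(C)(C)C
Why: DMAP-catalysed acylation puts Boc on the oxazolidinone nitrogen, which activates the ring carbonyl, and on the secondary C6 hydroxyl, which blocks retro-aldol in the next step; the tertiary bridgehead hydroxyl is too hindered to react.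

Step 11
Reactants: 16 N3,O6-bis(tert-butoxycarbonyl) derivative of 15
Product: 18 (1S,3S,4R,5S,6R)-3-(tert-butoxycarbonylamino)-6-(tert-butoxycarbonyloxy)-1,4-dihydroxybicyclo[3.3.1]non-7-en-9-one, via C4 methyl carbonate 17 (not isolated)
Conditions: Cs2CO3 (0.2 equiv), MeOH, 0 °C
Reagents that add atoms: none
Why: Nucleophilic acyl substitution: methoxide attacks the endocyclic carbonyl of the N-acylated carbamate, the N-Boc anion leaves, and the C4 methyl carbonate 17 is methanolysed, while the hindered tert-butyl carbonate and carbamate react far more slowly. C1 and C5 cannot enolise and the C6 oxygen is masked, so neither epimerisation nor retro-aldol is open.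

Step 12
Reactants: 19 δ-decalactone
Product: 20 6-pentyltetrahydro-2H-pyran-2-ol (lactol, anomer mixture)
Conditions: i-Bu2AlH (1.1 equiv), CH2Cl2, −78 °C; aq. potassium sodium tartrate
Reagents that add atoms: none
Why: Partial hydride reduction: the tetrahedral aluminate is stable at −78 °C and gives the lactol on work-up.

Step 13
Reactants: 20 6-pentyltetrahydro-2H-pyran-2-ol; 21 tert-butyl (triphenylphosphoranylidene)acetate
Product: 23 tert-butyl (E)-7-hydroxydodec-2-enoate (racemic), via open hydroxy aldehyde 22 (not isolated)
Conditions: toluene, 80 °C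
Reagents that add atoms: none
Why: Wittig olefination of the open-chain tautomer 22 with a stabilised ylide should give the (E)-enoate; the neutral medium avoids oxa-Michael closure of the hydroxyl onto the enoate.

Step 14
Reactants: 23 tert-butyl (E)-7-hydroxydodec-2-enoate
Product: 24 tert-butyl (E)-7-oxododec-2-enoate
Conditions: Dess–Martin periodinane, NaHCO3, CH2Cl2, rt
Reagents that add atoms: none
Why: Dess–Martin oxidation of the secondary alcohol removes the only stereocentre of the chain without isomerising the enoate.

Step 15
Reactants: 24 tert-butyl (E)-7-oxododec-2-enoate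
Product: 25 (E)-7-oxododec-2-enoic acid
Conditions: CF3CO2H/CH2Cl2 (1:4), 0 °C → rt
Reagents that add atoms: none
Why: Acidolysis of the tert-butyl ester with loss of 2-methylpropene (E1); base, which could trigger intramolecular Michael addition of the ketone enolate, is avoided.

Step 16
Reactants: 18 (1S,3S,4R,5S,6R)-3-(tert-butoxycarbonylamino)-6-(tert-butoxycarbonyloxy)-1,4-dihydroxybicyclo[3.3.1]non-7-en-9-one; 25 (E)-7-oxododec-2-enoic acid
Product: 27 (E)-N-[(1S,3S,4R,5R,6R)-1,4,6-trihydroxy-9-oxobicyclo[3.3.1]non-7-en-3-yl]-7-oxododec-2-enamide, via ammonium trifluoroacetate 26 (not isolated)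
Conditions: CF3CO2H/CH2Cl2 (1:3), anisole, 0 °C, evaporation; then 25, EDC·HCl, HOBt, i-Pr2NEt, DMF, 0 °C → rt
Reagents that add atoms: none
Why: Acidolysis removes both Boc groups while no epoxide is yet present, and the C6 carbinol cannot dehydrate toward the bridgehead. Carbodiimide amide coupling then acylates the amine selectively over the three hydroxyls.

Step 17
Reactants: 27 (E)-N-[(1S,3S,4R,5R,6R)-1,4,6-trihydroxy-9-oxobicyclo[3.3.1]non-7-en-3-yl]-7-oxododec-2-enamide
Product: 28 (E)-N-[(1S,3S,4R,5S,6S,7S,8S)-7,8-epoxy-1,4,6-trihydroxy-9-oxobicyclo[3.3.1]nonan-3-yl]-7-oxododec-2-enamide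
Conditions: VO(acac)2 (5 mol%), t-BuOOH (1.5 equiv, decane), CH2Cl2, 0 °C → rt
Reagents that add atoms: tert-butyl hydroperoxide, CC(C)(C)OO
Why: Hydroxyl-directed epoxidation: the pentavalent vanadium alkoxide–peroxide complex bound to the pseudoaxial C6 hydroxyl delivers oxygen to the same face of C7=C8, which is also the face away from ring A, setting C7 and C8 cis to the C6 hydroxyl. The electron-poor enamide alkene and the ketones should not react.

## Compound list

1 | 1-methoxycyclohexa-1,4-diene | COC1=CCC=CC1 | starting material
2 | 1-methoxy-7-oxabicyclo[4.1.0]hept-3-ene (racemic) | COC12CC=CCC1O2 | intermediate (not isolated)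
3 | (±)-6,6-dimethoxycyclohex-3-en-1-ol | OC1CC=CCC1(OC)OC | intermediate
4 | 6,6-dimethoxycyclohex-3-en-1-one | O=C1CC=CCC1(OC)OC | intermediate
5 | (R)-6,6-dimethoxycyclohex-3-en-1-ol | O[C@@H]1CC=CCC1(OC)OC | intermediate
6 | (R)-6,6-dimethoxycyclohex-3-en-1-yl 1H-imidazole-1-carboxylate | O=C(O[C@@H]1CC=CCC1(OC)OC)n1ccnc1 | intermediate (not isolated)
7 | (R)-6,6-dimethoxycyclohex-3-en-1-yl N-hydroxycarbamate | ONC(=O)O[C@@H]1CC=CCC1(OC)OC | intermediate
8 | (R)-6,6-dimethoxycyclohex-3-en-1-yl N-(pentafluorobenzoyloxy)carbamate | O=C(ONC(=O)O[C@@H]1CC=CCC1(OC)OC)c1c(F)c(F)c(F)c(F)c1F | intermediate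
9 | (1R,5S,6R)-6-hydroxy-8,8-dimethoxy-2-oxa-4-azabicyclo[3.3.1]nonan-3-one | O=C1N[C@H]2C[C@@H](O1)C(OC)(OC)C[C@H]2O | intermediate
10 | (3aS,5R,7aR)-5-hydroxy-6,6-dimethoxyhexahydro-1,3-benzoxazol-2(3H)-one | O=C1N[C@H]2C[C@@H](O)C(OC)(OC)C[C@H]2O1 | intermediate
11 | (3aS,5R,7aR)-5-hydroxyhexahydro-1,3-benzoxazole-2,6-dione (ring A ketone) | O=C1N[C@H]2C[C@@H](O)C(=O)C[C@H]2O1 | intermediate
12 | propynal | C#CC=O | starting material
13 | (3aS,5S,7aR)-5-hydroxy-5-[(E)-3-oxoprop-1-en-1-yl]hexahydro-1,3-benzoxazole-2,6-dione | O=C1N[C@H]2C[C@](O)(/C=C/C=O)C(=O)C[C@H]2O1 | intermediate (not isolated)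
14 | (3aS,5S,7aR)-5-hydroxy-5-[(Z)-3-oxoprop-1-en-1-yl]hexahydro-1,3-benzoxazole-2,6-dione | O=C1N[C@H]2C[C@](O)(/C=C\C=O)C(=O)C[C@H]2O1 | intermediate (not isolated)
15 | (1S,3S,4R,5R,6R)-3-amino-1,4,6-trihydroxybicyclo[3.3.1]non-7-en-9-one N3,O4-cyclic carbamate | O=C1N[C@H]2C[C@@]3(O)C(=O)[C@H]([C@H](O)C=C3)[C@H]2O1 | intermediate
16 | N3-(tert-butoxycarbonyl)-O6-(tert-butoxycarbonyl) derivative of 15 (1S,3S,4R,5R,6R) | CC(C)(C)OC(=O)N1[C@H]2C[C@@]3(O)C(=O)[C@H]([C@H](OC(=O)OC(C)(C)C)C=C3)[C@H]2OC1=O | intermediate
17 | (1S,3S,4R,5R,6R)-3-(tert-butoxycarbonylamino)-6-(tert-butoxycarbonyloxy)-1-hydroxy-4-(methoxycarbonyloxy)bicyclo[3.3.1]non-7-en-9-one | CC(C)(C)OC(=O)N[C@H]1C[C@@]2(O)C(=O)[C@H]([C@H](OC(=O)OC(C)(C)C)C=C2)[C@H]1OC(=O)OC | intermediate (not isolated)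
18 | (1S,3S,4R,5S,6R)-3-(tert-butoxycarbonylamino)-6-(tert-butoxycarbonyloxy)-1,4-dihydroxybicyclo[3.3.1]non-7-en-9-one | CC(C)(C)OC(=O)N[C@H]1C[C@@]2(O)C(=O)[C@H]([C@H](OC(=O)OC(C)(C)C)C=C2)[C@H]1O | intermediate
19 | δ-decalactone (6-pentyltetrahydro-2H-pyran-2-one, racemic) | CCCCCC1CCCC(=O)O1 | starting material
20 | 6-pentyltetrahydro-2H-pyran-2-ol | CCCCCC1CCCC(O)O1 | intermediate
21 | tert-butyl (triphenylphosphoranylidene)acetate | CC(C)(C)OC(=O)C=P(c1ccccc1)(c1ccccc1)c1ccccc1 | starting material
22 | 5-hydroxydecanal | CCCCCC(O)CCCC=O | intermediate (not isolated)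
23 | tert-butyl (E)-7-hydroxydodec-2-enoate (racemic) | CCCCCC(O)CCC/C=C/C(=O)OC(C)(C)C | intermediate
24 | tert-butyl (E)-7-oxododec-2-enoate | CCCCCC(=O)CCC/C=C/C(=O)OC(C)(C)C | intermediate
25 | (E)-7-oxododec-2-enoic acid | CCCCCC(=O)CCC/C=C/C(=O)O | intermediate
26 | (1S,3S,4R,5R,6R)-1,4,6-trihydroxy-9-oxobicyclo[3.3.1]non-7-en-3-ylammonium trifluoroacetate | [NH3+][C@H]1C[C@@]2(O)C(=O)[C@H]([C@H](O)C=C2)[C@H]1O.[O-]C(=O)C(F)(F)F | intermediate (not isolated)
27 | (E)-N-[(1S,3S,4R,5R,6R)-1,4,6-trihydroxy-9-oxobicyclo[3.3.1]non-7-en-3-yl]-7-oxododec-2-enamide | CCCCCC(=O)CCC/C=C/C(=O)N[C@H]1C[C@@]2(O)C(=O)[C@H]([C@H](O)C=C2)[C@H]1O | intermediate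
28 | (E)-N-[(1S,3S,4R,5S,6S,7S,8S)-7,8-epoxy-1,4,6-trihydroxy-9-oxobicyclo[3.3.1]nonan-3-yl]-7-oxododec-2-enamide | CCCCCC(=O)CCC/C=C/C(=O)N[C@H]1C[C@@]2(O)C(=O)[C@H]([C@H](O)[C@@H]3O[C@@H]32)[C@H]1O | target

## Step count and least certain steps

Total step count: 17. Longest linear sequence: 13 steps (steps 1–11, 16 and 17); the side chain takes steps 12–15.

**Step 9 (key step).** Most likely failure: propynal and the amine are consumed by conjugate addition at the amine nitrogen or at the C1 hydroxyl before the C1 enaminol reacts. Further possible failures: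
- carbonyl transposition between C9 and C1 through the enaminol (Heyns-type), which would send the annulation to the wrong α carbons;
- E1cB loss of the C4 carbamate oxygen through the C5 enamine before the aldol;
- trapping of the Z enal as a cyclic hemiacetal with the C1 hydroxyl.

**Step 6.** Most likely failure: the tethered imido-osmium species does not reach the ring alkene, which requires the carbamate pseudoaxial and a bridged six-membered azaglycolate. The reoxidant would then be lost by hydrolysis, or intermolecular oxidation would take over.

Fallback, from 5 back to 10 (bypassing steps 4–7): Cl3CCN with catalytic DBU gives the trichloroacetimidate F1. N-Iodosuccinimide closes it through nitrogen onto C3 with anti iodide at C4, giving the bridged iodo dihydro-oxazine F2. Methanolic HCl cleaves the imidate to the trans-iodo amine hydrochloride F3, and Boc2O with NaHCO3 gives the N-Boc trans-iodo amine F4. Warming with NaHCO3 in DMF lets the Boc carbonyl displace iodide with inversion at C4, closing the cis-fused oxazolidinone 10 directly.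

**Step 7.** Most likely failure: the carbamate shift stops at an equilibrium mixture, or proceeds between molecules to give oligomers.

Fallback, from 9 back to 10: hydrolysis with Ba(OH)2 in aqueous ethanol at 80 °C gives the amino diol F5. Carbonyldiimidazole then closes the kinetically favoured five-membered ring onto the vicinal cis C4 hydroxyl.

**Step 3.** Most likely failure: low enantioselectivity, because the ketal oxygens can bind boron and blur the large/small distinction, or hydroboration of the alkene.

Fallback, from 3 back to 5 (bypassing steps 2 and 3): kinetic resolution of racemic 3 with immobilised Candida antarctica lipase B and vinyl acetate. By the Kazlauskas rule the (R)-enantiomer should be acylated to the acetate F6, which is separated from the unreacted alcohol and cleaved with K2CO3 in methanol; at most half of the material is used.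

**Step 11.** Most likely failure: methanolysis of the C6 carbonate as well, after which the freed β-hydroxy ketone opens by retro-aldol under the basic conditions; α-ketol rearrangement of the C1 alkoxide is the second risk.

Fallback, from 15 back to 27 through 26: Et3SiCl with imidazole silylates the secondary C6 hydroxyl to give the C6 triethylsilyl ether F7. Boc2O with DMAP gives its N-Boc derivative F8, and Cs2CO3 in methanol opens the ring to the N-Boc amino alcohol F9, whose silyl ether is inert to methoxide. The acid stage of step 16 removes Boc and silyl groups together.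

## Further compounds

F1 | step 6 | (R)-6,6-dimethoxycyclohex-3-en-1-yl 2,2,2-trichloroacetimidate | N=C(O[C@@H]1CC=CCC1(OC)OC)C(Cl)(Cl)Cl
F2 | step 6 | (1R,5S,6S)-6-iodo-8,8-dimethoxy-3-(trichloromethyl)-2-oxa-4-azabicyclo[3.3.1]non-3-ene | ClC(Cl)(Cl)C1=N[C@H]2C[C@@H](O1)C(OC)(OC)C[C@@H]2I
F3 | step 6 | (1R,4S,5S)-5-amino-4-iodo-2,2-dimethoxycyclohexan-1-ol hydrochloride | [NH3+][C@H]1C[C@@H](O)C(OC)(OC)C[C@@H]1I.[Cl-]
F4 | step 6 | tert-butyl N-[(1S,2S,5R)-5-hydroxy-2-iodo-4,4-dimethoxycyclohexyl]carbamate | CC(C)(C)OC(=O)N[C@H]1C[C@@H](O)C(OC)(OC)C[C@@H]1I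
F5 | step 7 | (1R,2S,4R)-2-amino-5,5-dimethoxycyclohexane-1,4-diol | N[C@H]1C[C@@H](O)C(OC)(OC)C[C@H]1O
F6 | step 3 | (R)-6,6-dimethoxycyclohex-3-en-1-yl acetate | CC(=O)O[C@@H]1CC=CCC1(OC)OC
F7 | step 11 | C6 triethylsilyl ether of 15 | O=C1N[C@H]2C[C@@]3(O)C(=O)[C@H]([C@H](O[Si](CC)(CC)CC)C=C3)[C@H]2O1
F8 | step 11 | N3-(tert-butoxycarbonyl) derivative of the C6 triethylsilyl ether of 15 | CC(C)(C)OC(=O)N1[C@H]2C[C@@]3(O)C(=O)[C@H]([C@H](O[Si](CC)(CC)CC)C=C3)[C@H]2OC1=O
F9 | step 11 | 3-(tert-butoxycarbonylamino)-1,4-dihydroxy-6-(triethylsilyloxy)bicyclo[3.3.1]non-7-en-9-one (stereocentres as in 18) | CC(C)(C)OC(=O)N[C@H]1C[C@@]2(O)C(=O)[C@H]([C@H](O[Si](CC)(CC)CC)C=C2)[C@H]1O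
A1 | alternative 1 | methyl 4-O-benzyl-6-deoxy-3-O-(4-methoxybenzyl)-2-O-(tert-butyldimethylsilyl)-α-D-xylo-hex-5-enopyranoside | CO[C@H]1OC(=C)[C@@H](OCc2ccccc2)[C@H](OCc2ccc(OC)cc2)[C@H]1O[Si](C)(C)C(C)(C)C
A2 | alternative 1 | 2-benzyloxy-5-hydroxy-3-(4-methoxybenzyloxy)-4-(tert-butyldimethylsilyloxy)cyclohexanone (ring B ketone) | O=C1C[C@H](O)[C@H](O[Si](C)(C)C(C)(C)C)[C@@H](OCc2ccc(OC)cc2)[C@@H]1OCc1ccccc1
A3 | alternative 2 | 7,8-epoxy-6-(tert-butyldimethylsilyloxy)-9-oxo-1-(triethylsilyloxy)bicyclo[3.3.1]nonan-4-yl carbamate | NC(=O)O[C@H]1CC[C@@]2(O[Si](CC)(CC)CC)C(=O)[C@@H]1[C@H](O[Si](C)(C)C(C)(C)C)[C@@H]1O[C@@H]12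
A4 | alternative 2 | C3,C4 cis-fused oxazolidinone of 7,8-epoxy-6-(tert-butyldimethylsilyloxy)-1-(triethylsilyloxy)bicyclo[3.3.1]nonan-9-one | N4[C@H]1C[C@@]2(O[Si](CC)(CC)CC)C(=O)[C@H]([C@H](O[Si](C)(C)C(C)(C)C)[C@@H]3O[C@@H]32)[C@H]1OC4=O
A5 | alternative 3 | tert-butyl N-[(Z)-4,6-bis(tert-butyldimethylsilyloxy)-5-formyl-1-oxocyclooct-7-en-3-yl]carbamate (target locants) | CC(C)(C)OC(=O)N[C@H]1CC(=O)/C=C\[C@@H](O[Si](C)(C)C(C)(C)C)[C@@H](C=O)[C@H]1O[Si](C)(C)C(C)(C)C
A6 | alternative 3 | 3-(tert-butoxycarbonylamino)-4,6-bis(tert-butyldimethylsilyloxy)-1-hydroxybicyclo[3.3.1]non-7-en-9-one | CC(C)(C)OC(=O)N[C@H]1C[C@@]2(O)C(=O)[C@H]([C@H](O[Si](C)(C)C(C)(C)C)C=C2)[C@H]1O[Si](C)(C)C(C)(C)C
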